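## The problem

Target 27 is an achiral, fully aromatic pentacycle: a dibenzofuran (rings A and B) is fused through C1 and C2 of ring B to a dibenzo-1,4-dioxin, whose outer benzene ring (ring D) carries a 3,5-dihydroxyphenoxy group (ring E). There is no stereocentre, so nothing has to be set or relayed; every difficulty is positional. Ring D is the dense part: D1 bears the ring E ether, D2 a hydroxyl, D3 the only hydrogen, D4 a hydroxyl, and D5 and D6 the two dioxin oxygens. These are five contiguous oxygenated carbons with five different fates, which substitution of an arene cannot address one by one. The dioxin can close in two orientations; the target is the one in which the D5 oxygen sits on the bay carbon C1 of the dibenzofuran and the D6 oxygen on C2. All three ether bonds to ring D are diaryl ethers with ortho substituents on both sides, so each C–O bond formation is hindered and only the last can be intramolecular. The seven free phenols make the product electron-rich and easily oxidised in base or air, so they must travel as ethers and be released in a final acidic, non-oxidising step. The key step is possible because D3 and D4 can be the termini of a six-electron ring closure: D4, D5, D6 and D1 map onto the four carbons of a squarate ester, and D2–D3 onto a 1-alkoxyvinyl anion.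

## Retrosynthesis

**27 from 26.** The seven O–H bonds are traced back to six methyl ethers and one ethyl ether in 26. Alkyl ethers are the only phenol protection that survives every C–O coupling in the route, and one Lewis-acid operation removes them all. The forward reaction must cleave alkyl–oxygen bonds only; the diaryl ethers, the furan and the dioxin have no such bond.

**26 from 25 and 24.** The dioxin C–O bond between the D5 oxygen and C1 of the dibenzofuran is cut. It is the most hindered bond (bay position), so it is left for the intramolecular step, where only a six-membered closure is possible. Precursor 25 carries a free hydroxyl at D5 and chlorine at C1. It comes from 24 by removal of the one methyl group that is flanked by two oxygen substituents.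

**24 from 15 and 23.** The other dioxin C–O bond (D6 oxygen to C2) is cut, which splits the molecule into two halves of similar size. Cutting here and not at the ring E ether keeps the convergence late. The orientation of the dioxin is decided in this step and nowhere else. Phenol 15 has a single free hydroxyl (D6), and 23 has iodine at C2 and chlorine at C1, so the coupling must be chemoselective for iodine and must tolerate ortho substituents on both partners.

**23 back to 16 and 18.** The dibenzofuran is cut at the biaryl bond and the furan C–O bond. Quinone 17 and phenol 18 join by conjugate addition and cyclodehydration to give 20, in which the quinone delivers chlorine at C1, oxygen at C2 and methoxy at C3 in fixed positions. Because ring D supplies both dioxin oxygens, the C2 hydroxyl of 20 has to become a leaving group. This costs three steps (triflate 21, boronate 22, iodide 23) and is the price of the chosen ring D chemistry. Quinone 17 comes from phenol 16 by oxidation.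

**15 back to 8.** The isopropyl group at D6 of 14 is removed to give 15. Ether 14 comes from phenol 12 and aryl iodide 13 by O-arylation at D1. Phenol 12 comes from silyl ether 11, and 11 from catechol 10 by methylation. The decisive cut is 10 from 8. The two isopropyl ethers of 8 are chemically alike, but only the one at D5 has the free D4 hydroxyl as a neighbour. A boron Lewis acid bound to that phenol oxygen can remove the adjacent isopropyl group alone. This is the point at which D5 and D6 become different, and without it the dioxin orientation could not be controlled.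

**8 from 5, 4, 1 and 2.** Ring D is cut at the D3–D4 bond and traced to cyclobutenone 5. Compound 5 comes from squarate 2 and the anion of vinyl ether 1 via alcohol 4. All six ring carbons and all five oxygens are present in 5, each oxygen already in a distinct form (ketone, two isopropyl enol ethers, a silyl ether, an ethyl enol ether). The forward step must open the four-membered ring with the oxygen turning outward and close the six-membered ring.

## Roads not taken

**Alternative 1:** Ring D is bought as the quinone hub 2,3-dichloro-5-methoxy-1,4-benzoquinone A1. Its two chlorides are displaced in turn by the phenoxide of 18 and by 1-bromo-3,7,9-trimethoxydibenzofuran-2-ol A2 to give the bis(aryloxy)quinone A3. Reduction and ring closure onto the C–Br bond would follow.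
- Merits: addition–elimination on a chloroquinone is little affected by ortho substituents. The dibenzofuranol is used in its natural polarity (oxygen nucleophile, ortho halide for closure).
- In these two respects this road is better than the chosen plan. The chosen plan spends steps 11–13 reversing the polarity of C2 and must make a hindered copper-mediated ether (step 14).
- Weak points: the two chlorides differ only through the remote methoxy group. An aryloxy group on a quinone is itself a leaving group, so the order of entry can scramble and give the transposed isomer. A1 must also be made.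
- Against this the chosen plan sets positional certainty: every ring D oxygen is carried in a distinguishable form from step 3 on, and no step relies on kinetic discrimination between two near-equivalent leaving groups.

**Alternative 2:** The dibenzofuran is cut at the A–B biaryl bond and the furan C–O bond. Phloroglucinol A4 condenses with O-(3,4,5-trimethoxyphenyl)hydroxylamine A5, a [3,3] shift forms the biaryl bond, and loss of ammonia closes the furan to 1,2,3-trimethoxydibenzofuran-7,9-diol A6.
- Merits: one operation from two simple partners. Phloroglucinol is symmetric, so ring A raises no regiochemical question. As a dibenzofuran synthesis it is as short as steps 9–10 and avoids the ortho/para ambiguity of phenol 18 in step 10.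
- Weak points: A6 carries three undifferentiated methoxy groups at C1, C2 and C3, while the target needs two of them as dioxin oxygens and the third as a free hydroxyl. Both dioxin oxygens would then come from ring B, so ring D would have to be a 1,2-dielectrophile, which an oxygen-rich ring D does not offer.
- Comparison: this road solves rings A and B only. The chosen plan's compound 20 has chlorine at C1 and a free hydroxyl at C2 distinguished from the start, and the chosen key step solves ring D.

**Alternative 3:** Ring B and the furan are formed together. The 2-aryloxyfuran A7, carrying a tethered alkynylboronate, undergoes an intramolecular Diels–Alder reaction, and opening of the oxygen bridge gives 3,7,9-trimethoxy-1-(pinacolboryl)dibenzofuran-2-ol A8.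
- Merits: the tether dictates the regiochemistry, and A8 has boron at C1 and hydroxyl at C2, the best-differentiated ring B of all the roads.
- Weak points: A7 is an electron-rich, acid-labile 2-aryloxy-4-methoxyfuran with an alkynylboronate and needs a long preparation. The cycloaddition forms a strained bridged intermediate. The C2 oxygen is again a ring B nucleophile, and the bay-position boron is poorly placed for a hindered C–O coupling.
- Comparison: better differentiation at C1/C2 than 20, but more steps to reach it and no answer for ring D. The chosen plan reaches a usable dibenzofuran in two steps from commercial materials and keeps its single ring-forming risk in ring D.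

Key step: step 3

Remark: compounds 4 and 5 are racemic, and their one stereocentre is destroyed in step 3. 1-Iodo-3,5-dimethoxybenzene 13 and 2-chloro-6-methoxyphenol 16 are taken as commercial.

## Steps

Step 1
Reactants: 1 ethyl vinyl ether; 2 diisopropyl squarate
Product: 4 rac-4-(1-ethoxyvinyl)-4-hydroxy-2,3-diisopropoxycyclobut-2-en-1-one, via 1-ethoxyvinyllithium 3 (not isolated)
Conditions: 1 (excess), t-BuLi, THF, −78 → 0 °C; then 2, THF, −78 °C; H2O
Reagents that add atoms: none
Why: Deprotonation of the vinyl ether next to oxygen gives the acyl-anion equivalent 3, which adds 1,2 to one of the two equivalent carbonyls of the squarate at low temperature (the known organolithium addition to squarate esters). The new quaternary carbon forms as a racemate and is lost in step 3, and the neutral quench protects the enol ether.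

Step 2
Reactants: 4 rac-4-(1-ethoxyvinyl)-4-hydroxy-2,3-diisopropoxycyclobut-2-en-1-one
Product: 5 rac-4-[(tert-butyldimethylsilyl)oxy]-4-(1-ethoxyvinyl)-2,3-diisopropoxycyclobut-2-en-1-one
Conditions: TBSOTf, 2,6-lutidine, CH2Cl2, −78 → 0 °C
Reagents that add atoms: tert-butyldimethylsilyl trifluoromethanesulfonate, CC(C)(C)[Si](C)(C)OS(=O)(=O)C(F)(F)F
Why: Silyl triflate with a hindered pyridine base is the standard silylation of a tertiary alcohol, and the buffered medium keeps the acid-labile enol ether intact.

Step 3
Reactants: 5 rac-4-[(tert-butyldimethylsilyl)oxy]-4-(1-ethoxyvinyl)-2,3-diisopropoxycyclobut-2-en-1-one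
Product: 8 4-[(tert-butyldimethylsilyl)oxy]-5-ethoxy-2,3-diisopropoxyphenol, via dienylketene 6 (not isolated), via cyclohexadienone 7 (not isolated)
Conditions: toluene (dilute, degassed), 110 °C
Reagents that add atoms: none
Why: Heating breaks the bond between the carbonyl carbon and the quaternary carbon in a conrotatory 4π electrocyclic ring opening to give dienylketene 6. The silyloxy group, the stronger donor on the breaking carbon, rotates outward, so the 1-ethoxyvinyl group turns inward and ends cis to the ketene (Z geometry of 6). The ketene carbon then bonds to the vinyl CH2 terminus in a thermal disrotatory 6π electrocyclisation, which forms the D3–D4 bond and closes the six-membered carbocycle (ring D) as cyclohexadienone 7. Tautomerisation of 7 gives phenol 8, driven by aromatisation. The closest known reaction type is the thermal ring expansion of squarate-derived 4-alkenyl-4-hydroxy- or 4-silyloxycyclobutenones to hydroquinones or their mono-silyl ethers. No stereocentre is formed, and the racemic quaternary centre of 5 disappears. The one selectivity needed is the outward rotation of oxygen, secured by the donor oxygen on the quaternary carbon; connectivity then places the free hydroxyl at D4, isopropoxy at D5 and D6, silyloxy at D1, ethoxy at D2 and hydrogen at D3. Dilute, degassed solution limits ketene dimerisation and oxidation of the electron-rich product.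

Step 4
Reactants: 8 4-[(tert-butyldimethylsilyl)oxy]-5-ethoxy-2,3-diisopropoxyphenol
Product: 10 4-[(tert-butyldimethylsilyl)oxy]-5-ethoxy-3-isopropoxybenzene-1,2-diol, via cyclic chloroborate 9 (not isolated)
Conditions: BCl3 (1.05 equiv), CH2Cl2, −78 → −30 °C; aq. NaHCO3
Reagents that add atoms: none
Why: The free phenol binds boron first, and the boron then chelates the neighbouring isopropoxy oxygen and delivers chloride to its isopropyl group, giving chloroborate 9. This is the hydroxyl-directed Lewis-acid dealkylation known from polyalkoxyflavones, applied to the more labile isopropyl ether. With one equivalent of BCl3 at low temperature the remote isopropyl ether has no boron neighbour and should survive, as should the hindered aryl silyl ether.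

Step 5
Reactants: 10 4-[(tert-butyldimethylsilyl)oxy]-5-ethoxy-3-isopropoxybenzene-1,2-diol
Product: 11 tert-butyl(2-ethoxy-6-isopropoxy-4,5-dimethoxyphenoxy)dimethylsilane
Conditions: MeI, K2CO3, acetone, 50 °C, under argon
Reagents that add atoms: iodomethane, CI
Why: Williamson methylation of both catechol hydroxyls under mild carbonate conditions that a doubly ortho-substituted aryl silyl ether tolerates. After this step D6 is the only isopropyl ether.

Step 6
Reactants: 11 tert-butyl(2-ethoxy-6-isopropoxy-4,5-dimethoxyphenoxy)dimethylsilane
Product: 12 2-ethoxy-6-isopropoxy-4,5-dimethoxyphenol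
Conditions: Bu4NF, THF, 0 °C; H2O
Reagents that add atoms: none
Why: Fluoride cleaves the aryl silyl ether and touches nothing else. The phenol is an electron-rich hydroquinone monoether and is used at once under argon.

Step 7
Reactants: 12 2-ethoxy-6-isopropoxy-4,5-dimethoxyphenol; 13 1-iodo-3,5-dimethoxybenzene
Product: 14 2-(3,5-dimethoxyphenoxy)-1-ethoxy-3-isopropoxy-4,5-dimethoxybenzene
Conditions: CuI (cat.), picolinic acid (cat.), K3PO4, DMSO, 90 °C, argon
Reagents that add atoms: none
Why: Ullmann-type O-arylation. The picolinic acid/copper system is known to couple 2,6-disubstituted phenols, and the aryl iodide is unhindered.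

Step 8
Reactants: 14 2-(3,5-dimethoxyphenoxy)-1-ethoxy-3-isopropoxy-4,5-dimethoxybenzene
Product: 15 2-(3,5-dimethoxyphenoxy)-3-ethoxy-5,6-dimethoxyphenol
Conditions: BCl3 (1.5 equiv), CH2Cl2, −78 → −40 °C; MeOH at −78 °C
Reagents that add atoms: none
Why: BCl3 cleaves secondary-alkyl (isopropyl) aryl ethers at low temperature and leaves methyl, ethyl and diaryl ethers alone (known selectivity). The cold quench keeps the new boron-bound D6 oxygen from attacking the neighbouring D5 methoxy group.

Step 9
Reactants: 16 2-chloro-6-methoxyphenol
Product: 17 2-chloro-6-methoxy-1,4-benzoquinone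
Conditions: K2[ON(SO3)2] (2.2 equiv), KH2PO4 buffer, H2O/acetone, 0 °C → rt
Reagents that add atoms: potassium nitrosodisulfonate, [K+].[K+].[O]N(S(=O)(=O)[O-])S(=O)(=O)[O-]
Why: Teuber oxidation of a phenol with a free para position gives the para-quinone; the two ortho substituents block other pathways.

Step 10
Reactants: 17 2-chloro-6-methoxy-1,4-benzoquinone; 18 3,5-dimethoxyphenol
Product: 20 1-chloro-3,7,9-trimethoxydibenzofuran-2-ol, via biaryl hydroquinone 19 (not isolated)
Conditions: CF3CO2H (cat.), CH2Cl2, 0 °C → rt, 17 added slowly to 18; then TsOH (cat.), toluene, 110 °C with removal of water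
Reagents that add atoms: none
Why: Acid-catalysed Friedel–Crafts-type conjugate addition of the ortho carbon of 18 to the quinone at the free carbon next to chlorine (the free carbon next to methoxy is deactivated as the α-carbon of a vinylogous ester) gives 19. The phloroglucinol-type ring of 19 is readily protonated at carbon, so the two ortho hydroxyls condense to the furan. This is the known quinone–phenol route to 2-hydroxydibenzofurans and is redox-neutral overall.

Step 11
Reactants: 20 1-chloro-3,7,9-trimethoxydibenzofuran-2-ol
Product: 21 1-chloro-3,7,9-trimethoxydibenzofuran-2-yl trifluoromethanesulfonate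
Conditions: Tf2O, pyridine, CH2Cl2, 0 °C
Reagents that add atoms: trifluoromethanesulfonic anhydride, O=S(=O)(OS(=O)(=O)C(F)(F)F)C(F)(F)F
Why: Standard O-sulfonylation of a phenol; it turns the C2 oxygen into a leaving group.

Step 12
Reactants: 21 1-chloro-3,7,9-trimethoxydibenzofuran-2-yl trifluoromethanesulfonate
Product: 22 2-(1-chloro-3,7,9-trimethoxydibenzofuran-2-yl)-4,4,5,5-tetramethyl-1,3,2-dioxaborolane
Conditions: B2pin2, Pd(dppf)Cl2 (cat.), KOAc, 1,4-dioxane, 90 °C
Reagents that add atoms: bis(pinacolato)diboron, CC1(C)OB(OC1(C)C)B1OC(C)(C)C(C)(C)O1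
Why: Miyaura borylation. With the bidentate phosphine the aryl triflate undergoes oxidative addition while the hindered, electron-rich aryl chloride stays intact.

Step 13
Reactants: 22 2-(1-chloro-3,7,9-trimethoxydibenzofuran-2-yl)-4,4,5,5-tetramethyl-1,3,2-dioxaborolane
Product: 23 1-chloro-2-iodo-3,7,9-trimethoxydibenzofuran
Conditions: KI, CuI (cat.), 1,10-phenanthroline (cat.), MeOH/H2O, air, 80 °C
Reagents that add atoms: potassium iodide, [K+].[I-]
Why: Copper-catalysed aerobic iododeboronation replaces boron by iodine at the same carbon. Iodine enters as iodide, so the very electron-rich ring A is not iodinated as it would be by an electrophilic iodine source.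

Step 14
Reactants: 15 2-(3,5-dimethoxyphenoxy)-3-ethoxy-5,6-dimethoxyphenol; 23 1-chloro-2-iodo-3,7,9-trimethoxydibenzofuran
Product: 24 1-chloro-2-[2-(3,5-dimethoxyphenoxy)-3-ethoxy-5,6-dimethoxyphenoxy]-3,7,9-trimethoxydibenzofuran
Conditions: CuI, picolinic acid, K3PO4, DMSO, 90–100 °C, argon
Reagents that add atoms: none
Why: Ullmann-type O-arylation, chemoselective for the C–I bond over C–Cl. Since 15 has only the D6 hydroxyl free, the D6 oxygen is joined to C2 and the dioxin orientation is fixed. The ligand system is the one developed for ortho-substituted partners.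

Step 15
Reactants: 24 1-chloro-2-[2-(3,5-dimethoxyphenoxy)-3-ethoxy-5,6-dimethoxyphenoxy]-3,7,9-trimethoxydibenzofuran
Product: 25 2-[(1-chloro-3,7,9-trimethoxydibenzofuran-2-yl)oxy]-3-(3,5-dimethoxyphenoxy)-4-ethoxy-6-methoxyphenol
Conditions: BCl3 (2 equiv), CH2Cl2, −20 → 0 °C; aq. NaHCO3
Reagents that add atoms: none
Why: The D5 methoxy is the only alkyl ether flanked by two oxygen substituents, which twists it out of conjugation and makes it the most Lewis-basic. Such central methoxy groups of 1,2,3-trioxygenated arenes are the ones cleaved first by BCl3 (known regioselective demethylation), while methoxy groups with at most one oxygen neighbour remain.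

Step 16
Reactants: 25 2-[(1-chloro-3,7,9-trimethoxydibenzofuran-2-yl)oxy]-3-(3,5-dimethoxyphenoxy)-4-ethoxy-6-methoxyphenol
Product: 26 hexa-O-methyl mono-O-ethyl ether of 27: dioxin closed between the D6 and D5 oxygens and C2 and C1 of 3,7,9-trimethoxydibenzofuran, with ring D bearing 3,5-dimethoxyphenoxy (D1), ethoxy (D2) and methoxy (D4)
Conditions: Pd(OAc)2 (cat.), 2-di-tert-butylphosphino-2',4',6'-triisopropylbiphenyl (cat.), K3PO4, toluene, 100 °C
Reagents that add atoms: none
Why: Palladium-catalysed intramolecular C–O coupling of the aryl chloride with the only free phenol. The bulky dialkylbiarylphosphine promotes oxidative addition of the hindered chloride and C–O reductive elimination. Only the six-membered dioxin can form, so no regiochemical choice is left.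

Step 17
Reactants: 26 hexa-O-methyl mono-O-ethyl ether of 27
Product: 27 target CNP0256302.0: dibenzofuran-3,7,9-triol whose C2 and C1 are bridged through two oxygens to adjacent carbons D6 and D5 of ring D, which carries 3,5-dihydroxyphenoxy at D1 and hydroxyls at D2 and D4
Conditions: BBr3 (excess), CH2Cl2, −78 °C → rt; MeOH, then degassed aqueous work-up
Reagents that add atoms: none
Why: BBr3 cleaves all six methyl ethers and the ethyl ether at the alkyl–oxygen bond. Diaryl ethers, the furan and the dioxin have no alkyl–oxygen bond and survive, and the acidic, non-oxidising conditions suit the air-sensitive polyphenol.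

## Compound list

1 | ethyl vinyl ether | C=COCC | starting material
2 | diisopropyl squarate (3,4-diisopropoxycyclobut-3-ene-1,2-dione) | CC(C)OC1=C(OC(C)C)C(=O)C1=O | starting material
3 | 1-ethoxyvinyllithium | [Li]C(=C)OCC | intermediate (not isolated)
4 | rac-4-(1-ethoxyvinyl)-4-hydroxy-2,3-diisopropoxycyclobut-2-en-1-one | C=C(OCC)C1(O)C(OC(C)C)=C(OC(C)C)C1=O | intermediate
5 | rac-4-[(tert-butyldimethylsilyl)oxy]-4-(1-ethoxyvinyl)-2,3-diisopropoxycyclobut-2-en-1-one | C=C(OCC)C1(O[Si](C)(C)C(C)(C)C)C(OC(C)C)=C(OC(C)C)C1=O | intermediate
6 | (3Z)-4-[(tert-butyldimethylsilyl)oxy]-5-ethoxy-2,3-diisopropoxyhexa-1,3,5-trien-1-one (dienylketene) | O=C=C(OC(C)C)/C(OC(C)C)=C(/O[Si](C)(C)C(C)(C)C)C(OCC)=C | intermediate (not isolated)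
7 | 4-[(tert-butyldimethylsilyl)oxy]-5-ethoxy-2,3-diisopropoxycyclohexa-2,4-dien-1-one | O=C1CC(OCC)=C(O[Si](C)(C)C(C)(C)C)C(OC(C)C)=C1OC(C)C | intermediate (not isolated)
8 | 4-[(tert-butyldimethylsilyl)oxy]-5-ethoxy-2,3-diisopropoxyphenol | CCOc1cc(O)c(OC(C)C)c(OC(C)C)c1O[Si](C)(C)C(C)(C)C | intermediate
9 | 5-[(tert-butyldimethylsilyl)oxy]-2-chloro-6-ethoxy-4-isopropoxy-1,3,2-benzodioxaborole (cyclic chloroborate) | CCOc1cc2OB(Cl)Oc2c(OC(C)C)c1O[Si](C)(C)C(C)(C)C | intermediate (not isolated)
10 | 4-[(tert-butyldimethylsilyl)oxy]-5-ethoxy-3-isopropoxybenzene-1,2-diol | CCOc1cc(O)c(O)c(OC(C)C)c1O[Si](C)(C)C(C)(C)C | intermediate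
11 | tert-butyl(2-ethoxy-6-isopropoxy-4,5-dimethoxyphenoxy)dimethylsilane | CCOc1cc(OC)c(OC)c(OC(C)C)c1O[Si](C)(C)C(C)(C)C | intermediate
12 | 2-ethoxy-6-isopropoxy-4,5-dimethoxyphenol | CCOc1cc(OC)c(OC)c(OC(C)C)c1O | intermediate
13 | 1-iodo-3,5-dimethoxybenzene | COc1cc(I)cc(OC)c1 | starting material
14 | 2-(3,5-dimethoxyphenoxy)-1-ethoxy-3-isopropoxy-4,5-dimethoxybenzene | CCOc1cc(OC)c(OC)c(OC(C)C)c1Oc1cc(OC)cc(OC)c1 | intermediate
15 | 2-(3,5-dimethoxyphenoxy)-3-ethoxy-5,6-dimethoxyphenol | CCOc1cc(OC)c(OC)c(O)c1Oc1cc(OC)cc(OC)c1 | intermediate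
16 | 2-chloro-6-methoxyphenol | COc1cccc(Cl)c1O | starting material
17 | 2-chloro-6-methoxy-1,4-benzoquinone | COC1=CC(=O)C=C(Cl)C1=O | intermediate
18 | 3,5-dimethoxyphenol | COc1cc(O)cc(OC)c1 | starting material
19 | 2-chloro-3-(2-hydroxy-4,6-dimethoxyphenyl)-6-methoxybenzene-1,4-diol | COc1cc(O)c(-c2c(O)cc(OC)cc2OC)c(Cl)c1O | intermediate (not isolated)
20 | 1-chloro-3,7,9-trimethoxydibenzofuran-2-ol | COc1cc2oc3cc(OC)cc(OC)c3c2c(Cl)c1O | intermediate
21 | 1-chloro-3,7,9-trimethoxydibenzofuran-2-yl trifluoromethanesulfonate | COc1cc2oc3cc(OC)cc(OC)c3c2c(Cl)c1OS(=O)(=O)C(F)(F)F | intermediate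
22 | 2-(1-chloro-3,7,9-trimethoxydibenzofuran-2-yl)-4,4,5,5-tetramethyl-1,3,2-dioxaborolane | COc1cc2oc3cc(OC)cc(OC)c3c2c(Cl)c1B1OC(C)(C)C(C)(C)O1 | intermediate
23 | 1-chloro-2-iodo-3,7,9-trimethoxydibenzofuran | COc1cc2oc3cc(OC)cc(OC)c3c2c(Cl)c1I | intermediate
24 | 1-chloro-2-[2-(3,5-dimethoxyphenoxy)-3-ethoxy-5,6-dimethoxyphenoxy]-3,7,9-trimethoxydibenzofuran | CCOc1cc(OC)c(OC)c(Oc2c(OC)cc3oc4cc(OC)cc(OC)c4c3c2Cl)c1Oc1cc(OC)cc(OC)c1 | intermediate
25 | 2-[(1-chloro-3,7,9-trimethoxydibenzofuran-2-yl)oxy]-3-(3,5-dimethoxyphenoxy)-4-ethoxy-6-methoxyphenol | CCOc1cc(OC)c(O)c(Oc2c(OC)cc3oc4cc(OC)cc(OC)c4c3c2Cl)c1Oc1cc(OC)cc(OC)c1 | intermediate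
26 | hexa-O-methyl mono-O-ethyl ether of 27 (ring D: 3,5-dimethoxyphenoxy at D1, ethoxy at D2, methoxy at D4; dibenzofuran: 3,7,9-trimethoxy) | COc1cc(OC)cc(Oc2c(OCC)cc(OC)c3c2Oc2c(OC)cc4oc5cc(OC)cc(OC)c5c4c2O3)c1 | intermediate
27 | CNP0256302.0 (dibenzofuran-3,7,9-triol with C2 and C1 bridged by two oxygens to D6 and D5 of ring D; ring D bears 3,5-dihydroxyphenoxy at D1 and hydroxyls at D2 and D4) | Oc1cc(O)cc(Oc2c(O)cc(O)c3c2Oc2c(O)cc4oc5cc(O)cc(O)c5c4c2O3)c1 | target

## Step count and least certain steps

Total: 17 steps. Longest linear sequence: 12 steps (steps 1–8 and 14–17); the dibenzofuran branch (steps 9–13) joins at step 14.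

**Step 3 (key step).**
- Most likely failure: loss of the silyl group and over-oxidation of the very electron-rich product at 110 °C, or diversion of the ketene (dimerisation, trapping) if the ring opening is not cleanly oxygen-outward.
- Fallback, from 4 to 8: the free alcohol 4 is heated in toluene and the hydroquinone is oxidised in air with Ag2O to 2-ethoxy-5,6-diisopropoxy-1,4-benzoquinone F1, the classical quinone form of the same ring expansion. Na2S2O4 reduces F1 to 5-ethoxy-2,3-diisopropoxybenzene-1,4-diol F2. Pivaloyl chloride and pyridine acylate the less hindered hydroxyl (the one with an ortho hydrogen) to give 5-ethoxy-4-hydroxy-2,3-diisopropoxyphenyl pivalate F3. TBSOTf and 2,6-lutidine silylate the remaining hydroxyl to give 4-[(tert-butyldimethylsilyl)oxy]-5-ethoxy-2,3-diisopropoxyphenyl pivalate F4, and i-Bu2AlH removes the pivalate to give 8.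

**Step 4.**
- Most likely failure: a second dealkylation (loss of the remote isopropyl group) or loss of the silyl ether if boron is not held at the phenol oxygen. The two dioxin oxygens would then be indistinguishable again.
- Fallback, from 8 to 14, using the para relationship of D5 and D2 for differentiation: 8 is methylated (MeI, K2CO3) to tert-butyl(2-ethoxy-5,6-diisopropoxy-4-methoxyphenoxy)dimethylsilane F5 and desilylated with Bu4NF to 2-ethoxy-5,6-diisopropoxy-4-methoxyphenol F6. Coupling with 13 (CuI, picolinic acid, K3PO4) gives 2-(3,5-dimethoxyphenoxy)-1-ethoxy-3,4-diisopropoxy-5-methoxybenzene F7. (NH4)2Ce(NO3)6 oxidises the only para pair of oxygens that are both alkylated (D2 and D5) to 2-(3,5-dimethoxyphenoxy)-3-isopropoxy-5-methoxy-1,4-benzoquinone F8, which keeps the D6 isopropyl ether. Na2S2O4 gives 2-(3,5-dimethoxyphenoxy)-3-isopropoxy-5-methoxybenzene-1,4-diol F9. EtI and K2CO3 (one equivalent) ethylate the less hindered hydroxyl to give 3-(3,5-dimethoxyphenoxy)-4-ethoxy-2-isopropoxy-6-methoxyphenol F10, and methylation of the remaining hydroxyl gives 14.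

**Step 10.**
- Most likely failure: C–C bond formation at the carbon of 18 para to its hydroxyl (between the two methoxy groups), which cannot close to a furan, and redox exchange between 19 and unreacted 17.
- Fallback, from 17 to 20: the para position is blocked by using 4-bromo-3,5-dimethoxyphenol (COc1cc(O)cc(OC)c1Br) in the same condensation, giving 8-bromo-1-chloro-3,7,9-trimethoxydibenzofuran-2-ol F11. Hydrogenolysis (H2, Pd/C, NaOAc) removes the bromine selectively over the chlorine to give 20.

**Step 14.**
- Most likely failure: slow C–O bond formation at copper because both partners carry two ortho substituents, so that reduction of the C–I bond and oxidation of the phenoxide take over.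
- Fallback, from 22 to 24: boronate 22 is condensed with (2,4,6-trimethoxyphenyl)iodine diacetate to give (1-chloro-3,7,9-trimethoxydibenzofuran-2-yl)(2,4,6-trimethoxyphenyl)iodonium acetate F12. This arylates the potassium phenoxide of 15 without a metal at room temperature, a method known to give fully ortho-substituted diaryl ethers; the trimethoxyphenyl group is not transferred. The product is 24.

**Step 15.**
- Most likely failure: poor site selectivity of the demethylation (attack at a methoxy other than the flanked one, or at several).
- Fallback, from 24 to 27: (NH4)2Ce(NO3)6 oxidises the para-related D2 ethoxy and D5 methoxy groups of 24 to 3-[(1-chloro-3,7,9-trimethoxydibenzofuran-2-yl)oxy]-2-(3,5-dimethoxyphenoxy)-5-methoxy-1,4-benzoquinone F13. Na2S2O4 gives 3-[(1-chloro-3,7,9-trimethoxydibenzofuran-2-yl)oxy]-2-(3,5-dimethoxyphenoxy)-5-methoxybenzene-1,4-diol F14. The palladium-catalysed closure of step 16 then forms the dioxin from the D5 hydroxyl (the D2 hydroxyl cannot reach), giving the analogue of 26 with a free hydroxyl in place of ethoxy, F15. BBr3 converts F15 to 27.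

## Further compounds

F1 | step 3 | 2-ethoxy-5,6-diisopropoxy-1,4-benzoquinone | CCOC1=CC(=O)C(OC(C)C)=C(OC(C)C)C1=O
F2 | step 3 | 5-ethoxy-2,3-diisopropoxybenzene-1,4-diol | CCOc1cc(O)c(OC(C)C)c(OC(C)C)c1O
F3 | step 3 | 5-ethoxy-4-hydroxy-2,3-diisopropoxyphenyl pivalate | CCOc1cc(OC(=O)C(C)(C)C)c(OC(C)C)c(OC(C)C)c1O
F4 | step 3 | 4-[(tert-butyldimethylsilyl)oxy]-5-ethoxy-2,3-diisopropoxyphenyl pivalate | CCOc1cc(OC(=O)C(C)(C)C)c(OC(C)C)c(OC(C)C)c1O[Si](C)(C)C(C)(C)C
F5 | step 4 | tert-butyl(2-ethoxy-5,6-diisopropoxy-4-methoxyphenoxy)dimethylsilane | CCOc1cc(OC)c(OC(C)C)c(OC(C)C)c1O[Si](C)(C)C(C)(C)C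
F6 | step 4 | 2-ethoxy-5,6-diisopropoxy-4-methoxyphenol | CCOc1cc(OC)c(OC(C)C)c(OC(C)C)c1O
F7 | step 4 | 2-(3,5-dimethoxyphenoxy)-1-ethoxy-3,4-diisopropoxy-5-methoxybenzene | CCOc1cc(OC)c(OC(C)C)c(OC(C)C)c1Oc1cc(OC)cc(OC)c1
F8 | step 4 | 2-(3,5-dimethoxyphenoxy)-3-isopropoxy-5-methoxy-1,4-benzoquinone | COC1=CC(=O)C(Oc2cc(OC)cc(OC)c2)=C(OC(C)C)C1=O
F9 | step 4 | 2-(3,5-dimethoxyphenoxy)-3-isopropoxy-5-methoxybenzene-1,4-diol | COc1cc(O)c(Oc2cc(OC)cc(OC)c2)c(OC(C)C)c1O
F10 | step 4 | 3-(3,5-dimethoxyphenoxy)-4-ethoxy-2-isopropoxy-6-methoxyphenol | COc1cc(OCC)c(Oc2cc(OC)cc(OC)c2)c(OC(C)C)c1O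
F11 | step 10 | 8-bromo-1-chloro-3,7,9-trimethoxydibenzofuran-2-ol | COc1cc2oc3cc(OC)c(Br)c(OC)c3c2c(Cl)c1O
F12 | step 14 | (1-chloro-3,7,9-trimethoxydibenzofuran-2-yl)(2,4,6-trimethoxyphenyl)iodonium acetate | COc1cc2oc3cc(OC)cc(OC)c3c2c(Cl)c1[I+]c1c(OC)cc(OC)cc1OC.CC(=O)[O-]
F13 | step 15 | 3-[(1-chloro-3,7,9-trimethoxydibenzofuran-2-yl)oxy]-2-(3,5-dimethoxyphenoxy)-5-methoxy-1,4-benzoquinone | COC1=CC(=O)C(Oc2cc(OC)cc(OC)c2)=C(Oc2c(OC)cc3oc4cc(OC)cc(OC)c4c3c2Cl)C1=O
F14 | step 15 | 3-[(1-chloro-3,7,9-trimethoxydibenzofuran-2-yl)oxy]-2-(3,5-dimethoxyphenoxy)-5-methoxybenzene-1,4-diol | COc1cc(O)c(Oc2cc(OC)cc(OC)c2)c(Oc2c(OC)cc3oc4cc(OC)cc(OC)c4c3c2Cl)c1O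
F15 | step 15 | analogue of 26 with a free hydroxyl at D2 in place of ethoxy | COc1cc(OC)cc(Oc2c(O)cc(OC)c3c2Oc2c(OC)cc4oc5cc(OC)cc(OC)c5c4c2O3)c1
A1 | alternative 1 | 2,3-dichloro-5-methoxy-1,4-benzoquinone | COC1=CC(=O)C(Cl)=C(Cl)C1=O
A2 | alternative 1 | 1-bromo-3,7,9-trimethoxydibenzofuran-2-ol | COc1cc2oc3cc(OC)cc(OC)c3c2c(Br)c1O
A3 | alternative 1 | 2-(3,5-dimethoxyphenoxy)-3-[(1-bromo-3,7,9-trimethoxydibenzofuran-2-yl)oxy]-5-methoxy-1,4-benzoquinone | COC1=CC(=O)C(Oc2cc(OC)cc(OC)c2)=C(Oc2c(OC)cc3oc4cc(OC)cc(OC)c4c3c2Br)C1=O
A4 | alternative 2 | phloroglucinol | Oc1cc(O)cc(O)c1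
A5 | alternative 2 | O-(3,4,5-trimethoxyphenyl)hydroxylamine | COc1cc(ON)cc(OC)c1OC
A6 | alternative 2 | 1,2,3-trimethoxydibenzofuran-7,9-diol | COc1cc2oc3cc(O)cc(O)c3c2c(OC)c1OC
A7 | alternative 3 | 2-{3,5-dimethoxy-2-[(4,4,5,5-tetramethyl-1,3,2-dioxaborolan-2-yl)ethynyl]phenoxy}-4-methoxyfuran | COc1coc(Oc2cc(OC)cc(OC)c2C#CB2OC(C)(C)C(C)(C)O2)c1
A8 | alternative 3 | 3,7,9-trimethoxy-1-(pinacolboryl)dibenzofuran-2-ol | COc1cc2oc3cc(OC)cc(OC)c3c2c(B2OC(C)(C)C(C)(C)O2)c1O
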